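The data were generated by integration from invented constants; scatter was added.

You asked for a quick number on the target, with the hunch that this flask had already stopped, and I agreed.

in all of them: starting material 0.077 M
- spring: solid reagent 1.2 equiv; the very flask that is asked about, followed so far
- flask: solid reagent 1.20 equiv; time 30 h

- spring (time / h: target / %): 2.00: 7.2; 6.00: 21.8; 12.0: 30.4; 15.0: 31.6; 25.0: 33.4

(each reading ± 1 percentage point)

- Sunday's: at 30 h add starting material, 50.0 % of the amount charged, then wait 30 h
- Wednesday's: change nothing and wait 30 h more
- Thursday's: at 30 h take out 90 % of the target then present, then wait 30 h

- as a solid, counted per litre of solution: solid reagent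
- target that was removed still counts
- the numbers in the tables scatter with a standard deviation of 1 percentage point
- at the start none of the solid reagent is in solution
- additions bring no volume worth counting

1. target, in percent of the starting material first charged, at 30 h
2. which option adds most target ("none" when 2 percentage points or less is all one gets) (Sunday's / Wednesday's / Thursday's / none)
3. target present, with what was taken out counted in, in percent of the starting material first charged, after Wednesday's
4. target present, with what was taken out counted in, in percent of the starting material first charged, after Thursday's

1. From 15.0 h to 25.0 h the target rose 1.8 percentage points, with a scatter of 1 point. I took that as a plateau, so I put the target near 33.4 % at 30 h and after Wednesday's.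
2. I read this plateau, with starting material left, as two rates that had met. I assumed that a by-product forms one for one with the target and that the solid holds a dissolved partner steady. The forward rate then goes with [starting material], the back rate with [target]².
3. So I carried the plateau quotient, [target]²/[starting material] at rest (thermodynamic control), 0.0129 M, read from the 25.0 h reading.
4. From it I reckoned a gain of 9 points for Sunday's. For Thursday's, with the by-product staying in, I reckoned 15 points, which is more and ends at 48.1 %.
5. The forecast said 33.9 %, Thursday's, 34 % and 54 % (range 34 % to 57 %): “The likeliest reading is an equilibrium”. On Thursday's it stands above my 48.1 %.

The flask gave 33.6 %, Thursday's, 33.6 % and 48.4 %.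

    starting material + partner ⇌ target + by-product (K = 3.20, k = 0.00680 M⁻¹ s⁻¹)
    solid reagent ⇌ partner, rate k2*(cs2 - [partner]) while solid is left; crystals form when [partner] > cs2 (solubility = 4.10 mM, k = 4.90 × 10⁻⁴ s⁻¹)

At 4.09 h partner was made 1.07 times as fast as it was used up, each step taken net. Partner stood at 0.00394 M at 15.0 h and 0.00410 M at 30.0 h, with solid reagent at 67.6 % of its charge. In a like flask with 0.019 M of starting material, 0.0129 M gives 55.2 % of target. That flask ended with 55.4 % of target and partner at 0.00410 M.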